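The readings are simulated from invented constants.

A bench chemist handed a flask in which starting material and partner combine to target reaches first for one plain rule, and so did I: I tried a single constant k in rate = k[starting material][partner] on each run, because that rate integrates in closed form.

| flask | starting material | partner | target | time |
|---|---|---|---|---|
| maple | 1.00 M | 1.10 M |  |  |
| larch | 0.600 M | 0.700 M |  |  |
| birch | 1.00 M | 1.10 M | 0.500 M |  |
| oak | 1.00 M | 0.550 M |  |  |
| cedar | 0.500 M | 0.550 M |  | 17 min |

| run | time / min | [target] / M |
|---|---|---|
| maple run | 2.8 | 0.060 |
| maple run | 5.7 | 0.167 |
| maple run | 8.5 | 0.185 |
| maple run | 11 | 0.258 |
| maple run | 14 | 0.310 |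
| maple run | 17 | 0.360 |
| larch run | 2.8 | 0.028 |
| larch run | 5.7 | 0.036 |
| larch run | 8.5 | 0.061 |
| larch run | 11 | 0.099 |
| larch run | 14 | 0.115 |
| larch run | 17 | 0.132 |
| birch run | 2.8 | 0.629 |
| birch run | 5.7 | 0.715 |
| birch run | 8.5 | 0.801 |
| birch run | 11 | 0.851 |
| birch run | 14 | 0.928 |
| birch run | 17 | 0.985 |
| oak run | 2.8 | 0.036 |
| oak run | 5.7 | 0.060 |
| oak run | 8.5 | 0.089 |
| oak run | 11 | 0.118 |
| oak run | 14 | 0.154 |
| oak run | 17 | 0.161 |

(readings scatter by 0.01 M)

- Overall: starting material + partner -> target.
- Constant volume, constant temperature.
- A reading of a species includes what of it is bound.
- "The second partner" is partner.
- An order is taken over about fifteen percent of the charge, up and down.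

1. order of the initial rate in [partner], near the charge of the maple run, the rate being that where two percent of its starting material are target
2. order of the initial rate in [starting material], near the charge of the maple run, the rate being that where two percent of its starting material are target (one fixed amount of target, the same in the runs compared)
3. the larch run starts with 0.400 M less of starting material and of partner than the maple run, and with no target. Compared where both hold the same amount of starting material, once fifteen percent of what the larch run was charged with has turned into target, is the larch run faster, slower or alike (within a tenth)?
4. target in the cedar run at 17 min, as a share of the starting material charged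
5. which of these the readings show (the second partner is lost by itself / the product reacts on with the second partner / the substrate pairs with itself / the product speeds the reaction / the two partners rest in a complex)

The closed form, with "start" marking the charge, is

ln( [partner]·[starting material]start / ([starting material]·[partner]start) ) = k·([partner]start − [starting material]start)·t

I put in the last larch reading, 0.132 M at 17 min, and got

k(larch) = 0.0232 M⁻¹ min⁻¹

The birch run was charged with 0.500 M of target and read 0.985 M at 17 min, so it had made 0.485 M, which gave

k(birch) = 0.0483 M⁻¹ min⁻¹

That was where the rule stopped working, since the birch constant came out at twice the larch constant, while the scatter of 0.01 M is 7.58% of the larch reading. The mean target of the birch run, between charge and last reading, was 0.742 M, against 0.0660 M in the larch run, so I read the constant as growing with target, which is autocatalysis, and drew a straight line through the two readings: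

k = kfree·(1 + [target]/Pc)

kfree = 0.0208 M⁻¹ min⁻¹

Pc = 0.561 M

Pc is the amount of target at which the target-carried part of the constant equals the target-free part, and I called it the crossover target.

The cedar run is charged with no target, so I solved the closed form first with kfree, which gave 0.0820 M of target at 17 min. The mean target of that pass raised the constant to 0.0223 M⁻¹ min⁻¹, and a second pass gave 0.0870 M, which is 17.4% of the starting material charged.

The forecast, made by someone who saw only these runs, gave orders of 1 in [partner] and 1 in [starting material], the larch run slower, 17.3% for the cedar run, lower than my figure, and the verdict that the product speeds the reaction, with the remark “acceleration offsets consumption”.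

The cedar run gave 17.1% of its starting material as target, the orders came out at 1.2 in [partner] and 1.0 in [starting material], the larch run was slower than the maple run at equal starting material, and the readings show that the product speeds the reaction, with these steps behind them:

    2 partner ⇌ reagent dimer, settled at all times (2.490 M⁻¹)
    starting material + reagent dimer → target + partner (0.07500 M⁻¹ min⁻¹)
    starting material + partner + target → 2 target (0.07980 M⁻² min⁻¹)

Where the larch and maple runs hold the same starting material, they also hold the same partner, since the larch run was charged with 0.400 M less of each. There the larch run, with 0.0900 M of target against 0.490 M in the maple run, went at 0.64 of the maple rate, and the crossover target applied to those two amounts gives 0.619.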